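(The numbers of this flask are assumed; the result is computed.)

The time of reading is what we have to choose: take the flask off at 30 min (delta) or leave it until 50 min (beta). The charges are the same.

all flasks: free monomer 0.050 M; initiator 1.2 mM

|  | time |
|---|---|
| delta | 30 min |
| beta | 50 min |

    free monomer + initiator → living end + monomer in chains (k1 = 4.7 /M/min)
    monomer in chains + living end → free monomer + living end, rate k2*[living end] as long as [monomer in chains] is above zero (k2 = 0.28 /min)
    free monomer + living end → monomer in chains + living end, rate k3*[living end]*[free monomer] (k3 = 38 /M/min)
    2 initiator → spent initiator (k4 = 180 /M/min)

- where a step has two of a species, its rate is k times that concentration squared, and two are used at each turn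
- the average divides the monomer in chains by the number of chains begun, living and dead together
- run time (delta): 30 min

- which of the two ends with the longer chains by the average number of monomer units in a chain (chains begun, living or dead) ("neither" if they lie within 10%) (delta / beta / neither)
- average number of monomer units in a chain (chains begun, living or dead) at the end, delta
- average number of monomer units in a chain (chains begun, living or dead) at the end, beta

We reckon the chains first. Initiator leaves by two steps, starting chains or turning into spent initiator. The ratio of those two losses integrates to a logarithm, and with [free monomer] held at its charge, chains begun come to 0.681 mM.

While [living end] stands there, free monomer falls pseudo-first-order towards a floor of 7.37 mM, where adding and losing balance. The relaxation time, 38.6 min, is one over k3 times [living end]. Because initiator lasts about 4.26 min under chain starting, shorter than that time, we treat [living end] as constant from the start.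

In logarithms, the gap to the floor loses a power of ten every 88.8 min. The length tends to 62.6. So we expect 33.8 for delta and 45.4 for beta. The ratio is 1.34, larger than the 10% margin allows, so we leave the flask until 50 min.

The forecast says beta, with 32 for delta and 44 for beta, a little below our figures. Its ground is that free monomer is “still falling at 30 minutes”.

The simulation gives beta, with 31.8 for delta and 44.3 for beta.

In delta at 30.0 min, monomer in chains is still made 3.88 times faster than it returns to free monomer, while delta's 30 min is shorter than the relaxation time of 38.6 min and beta's 50 min is longer. For the flask delta left until 80 min, the same relaxation time gives a length of 54.7, and that flask reads 54.4.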